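The key step exploits the five-membered 2H-naphtho[1,8-bc]furan ring, whose C(spiro)–O bridge spans the peri carbons C1 and C8 of the naphthalene and whose spiro N,O-ketal carbon sits at the carboxylic oxidation level. Cutting C1–C(spiro) and O–C8 reveals an imide carbonyl (electrophilic carbon, nucleophilic oxygen once attacked) and a peri-ambiphilic naphthalene: C1 as aryllithium beside the C2 oxygen, C8 as bromide. In one flask the aryllithium adds to the methoxy-flanked carbonyl of a 3-methoxyphthalimide and the unquenched tertiary alkoxide is O-arylated at C8 under chiral palladium catalysis, which sets the spiro centre by dynamic kinetic resolution. Hydrogenolysis of two benzyl ethers then gives the target.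

Key step: step 6

Numbering: naphthalene atoms are numbered as in 8-bromo-6-methylnaphthalen-2-ol (C1 ends on the spiro carbon, C2 carries the later free hydroxyl, C8 ends on the ring oxygen).

Assumption: the sense of induction of the chiral ligand in step 6 cannot be derived in advance; the antipode of Tol-BINAP that favours the (R)-spirocycle is meant, and the first run shows which it is.

Step 1
Reactants: 1 2-(2-bromo-4-methylphenyl)acetic acid
Product: 4 8-bromo-6-methyl-3,4-dihydronaphthalen-2(1H)-one, via acid chloride 2 (not isolated), via chloroethyl ketone 3 (not isolated)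
Conditions: (COCl)2, DMF (cat.), CH2Cl2, rt; then AlCl3, ethylene, CH2Cl2, −10 °C to rt
Reagents that add atoms: ethylene, C=C
Why: Friedel–Crafts acylation of ethylene by the arylacetyl chloride and ring closure of the resulting 2-chloroethyl ketone by intramolecular Friedel–Crafts alkylation is the standard 2-tetralone synthesis, and the single free ortho position (the other carries bromine) fixes the regiochemistry.

Step 2
Reactants: 4 8-bromo-6-methyl-3,4-dihydronaphthalen-2(1H)-one
Product: 5 8-bromo-6-methylnaphthalen-2-ol
Conditions: DDQ (1.05 equiv), 1,4-dioxane, 80 °C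
Reagents that add atoms: none
Why: Quinone dehydrogenation of the easily enolised 2-tetralone, driven by aromatisation, should give the 2-naphthol without touching the aryl bromide.

Step 3
Reactants: 5 8-bromo-6-methylnaphthalen-2-ol
Product: 6 8-bromo-1-iodo-6-methylnaphthalen-2-ol
Conditions: NIS (1.05 equiv), MeCN, 0 °C, dark
Reagents that add atoms: N-iodosuccinimide, O=C1CCC(=O)N1I
Why: Electrophilic aromatic iodination of a 2-naphthol occurs at C1, the alpha position ortho to the hydroxyl, which is far more nucleophilic than C3 even though it lies peri to bromine.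

Step 4
Reactants: 6 8-bromo-1-iodo-6-methylnaphthalen-2-ol
Product: 7 2-(benzyloxy)-8-bromo-1-iodo-6-methylnaphthalene
Conditions: BnBr, K2CO3, DMF, rt
Reagents that add atoms: benzyl bromide, BrCc1ccccc1
Why: Williamson etherification of the naphthoxide masks the acidic OH before the organolithium step with a group that is later removed by neutral hydrogenolysis.

Step 5
Reactants: 8 3-methoxyphthalic anhydride (4-methoxy-2-benzofuran-1,3-dione); 9 2-(benzyloxy)ethan-1-amine
Product: 10 2-[2-(benzyloxy)ethyl]-4-methoxyisoindoline-1,3-dione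
Conditions: AcOH, 110 °C
Reagents that add atoms: none
Why: Thermal condensation of a cyclic anhydride with a primary amine (imide formation) should give the N-alkylphthalimide, the benzyl ether being inert to hot acetic acid.

Step 6
Reactants: 7 2-(benzyloxy)-8-bromo-1-iodo-6-methylnaphthalene; 10 2-[2-(benzyloxy)ethyl]-4-methoxyisoindoline-1,3-dione
Product: 13 (R)-3'-(benzyloxy)-2-[2-(benzyloxy)ethyl]-7-methoxy-7'-methylspiro[isoindoline-1,2'-naphtho[1,8-bc]furan]-3-one, via aryllithium 11 (not isolated), via lithium alkoxide 12 (not isolated)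
Conditions: 7, t-BuLi (2.0 equiv), Et2O/THF, −78 °C; then 10, −78 to 0 °C; then Pd2(dba)3 (2.5 mol %), Tol-BINAP (6 mol %, enantiomer giving the (R)-spirocycle), toluene, 80 °C, same flask
Reagents that add atoms: none
Why: Proposed new method: iodine–lithium exchange (iodide reacts before the peri bromide; the second equivalent of t-BuLi destroys t-BuI) gives 11, whose addition to the methoxy-flanked carbonyl of 10 (site preference expected from lithium bridging the methoxy and carbonyl oxygens, as in hydride reductions of 3-alkoxyphthalimides) forms the C1–C(spiro) bond and alkoxide 12; zerovalent palladium then inserts into the peri C8–Br bond, the alkoxide binds divalent palladium to give a six-membered pallada-oxacycle, and C–O reductive elimination contracts it to the five-membered 2H-naphtho[1,8-bc]furan ring. The closest known reactions are aryllithium addition to N-alkylphthalimides and the palladium/Tol-BINAP-catalysed intramolecular etherification of tertiary alcohols with aryl bromides (Buchwald–Hartwig C–O coupling); running them in one flask on the unquenched alkoxide and the enantioselective, dynamic-kinetic version are new. The spiro stereocentre is controlled by the ligand: 12 racemises by ring–chain tautomerism through the 2-aroylbenzamide anion, and the chiral palladium complex should carry one enantiomer through alkoxide binding and reductive elimination faster (Curtin–Hammett), after which the N,O-ketal is configurationally fixed. Selectivities needed are iodide over bromide in the exchange (halogen difference), proximal over distal imide carbonyl (chelation), and O-arylation without β-hydride loss (the alkoxide is tertiary).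

Step 7
Reactants: 13 (R)-3'-(benzyloxy)-2-[2-(benzyloxy)ethyl]-7-methoxy-7'-methylspiro[isoindoline-1,2'-naphtho[1,8-bc]furan]-3-one
Product: 14 (R)-3'-hydroxy-2-(2-hydroxyethyl)-7-methoxy-7'-methylspiro[isoindoline-1,2'-naphtho[1,8-bc]furan]-3-one
Conditions: H2 (1 atm), Pd/C (10 wt %), EtOAc/EtOH, rt
Reagents that add atoms: none
Why: Catalytic hydrogenolysis cleaves the aryl and the primary alkyl benzyl ether under neutral conditions that should neither ionise nor reduce the hindered quaternary N-acyl N,O-ketal, so the spiro centre set in step 6 is carried through unchanged.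

Compound list
1 | 2-(2-bromo-4-methylphenyl)acetic acid | Cc1ccc(CC(=O)O)c(Br)c1 | starting material
2 | 2-(2-bromo-4-methylphenyl)acetyl chloride | Cc1ccc(CC(=O)Cl)c(Br)c1 | intermediate
3 | 1-(2-bromo-4-methylphenyl)-4-chlorobutan-2-one | Cc1ccc(CC(=O)CCCl)c(Br)c1 | intermediate
4 | 8-bromo-6-methyl-3,4-dihydronaphthalen-2(1H)-one | Cc1cc(Br)c2c(c1)CCC(=O)C2 | intermediate
5 | 8-bromo-6-methylnaphthalen-2-ol | Cc1cc(Br)c2cc(O)ccc2c1 | intermediate
6 | 8-bromo-1-iodo-6-methylnaphthalen-2-ol | Cc1cc(Br)c2c(I)c(O)ccc2c1 | intermediate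
7 | 2-(benzyloxy)-8-bromo-1-iodo-6-methylnaphthalene | Cc1cc(Br)c2c(I)c(OCc3ccccc3)ccc2c1 | intermediate
8 | 3-methoxyphthalic anhydride | COc1cccc2c1C(=O)OC2=O | starting material
9 | 2-(benzyloxy)ethan-1-amine | NCCOCc1ccccc1 | starting material
10 | 2-[2-(benzyloxy)ethyl]-4-methoxyisoindoline-1,3-dione | COc1cccc2c1C(=O)N(CCOCc1ccccc1)C2=O | intermediate
11 | [2-(benzyloxy)-8-bromo-6-methylnaphthalen-1-yl]lithium | Cc1cc(Br)c2c([Li])c(OCc3ccccc3)ccc2c1 | intermediate
12 | lithium 2-[2-(benzyloxy)ethyl]-1-[2-(benzyloxy)-8-bromo-6-methylnaphthalen-1-yl]-7-methoxy-3-oxoisoindolin-1-olate (racemising) | COc1cccc2c1C(O[Li])(c1c(OCc3ccccc3)ccc3cc(C)cc(Br)c13)N(CCOCc1ccccc1)C2=O | intermediate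
13 | (R)-3'-(benzyloxy)-2-[2-(benzyloxy)ethyl]-7-methoxy-7'-methylspiro[isoindoline-1,2'-naphtho[1,8-bc]furan]-3-one | COc1cccc2c1[C@@]1(Oc3cc(C)cc4ccc(OCc5ccccc5)c1c34)N(CCOCc1ccccc1)C2=O | intermediate
14 | (R)-3'-hydroxy-2-(2-hydroxyethyl)-7-methoxy-7'-methylspiro[isoindoline-1,2'-naphtho[1,8-bc]furan]-3-one | COc1cccc2c1[C@@]1(Oc3cc(C)cc4ccc(O)c1c34)N(CCO)C2=O | target

Total steps: 7. Longest linear sequence: 6 steps (steps 1, 2, 3, 4, 6, 7).

Steps most likely to fail

1. Step 6 (proposed new method). The chiral catalyst may discriminate the two equilibrating alkoxides poorly, or the palladium stage may stall in the lithium-salt-laden mixture at the congested peri bromide. The fallback uses known chemistry, sets out from 7 and 10 and returns at 13. The aryllithium addition is run alone and quenched with aqueous NH4Cl to isolate the racemic hydroxy lactam 2-[2-(benzyloxy)ethyl]-3-[2-(benzyloxy)-8-bromo-6-methylnaphthalen-1-yl]-3-hydroxy-4-methoxyisoindolin-1-one F1. The ring is then closed under established intramolecular etherification conditions for tertiary alcohols (Pd(OAc)2, racemic Tol-BINAP, NaOt-Bu, toluene, 100 °C) to the racemic spirocycle F2. F2 is resolved by preparative chiral-phase SFC; the (R)-enantiomer is 13 and the (S)-enantiomer F3 is set aside.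

2. Step 7. During the slow cleavage of the primary alkyl benzyl ether the benzylic spiro C–O bond may be hydrogenolysed, or the configuration may erode once the free naphthol is exposed for long. The fallback changes the protecting-group plan, sets out from 8 and returns at 14. Anhydride 8 is condensed with 2-[(tert-butyldimethylsilyl)oxy]ethan-1-amine (AcOH-free: toluene, Et3N, reflux) to the silyl imide 2-{2-[(tert-butyldimethylsilyl)oxy]ethyl}-4-methoxyisoindoline-1,3-dione F4. Step 6 is run with F4 in place of 10, through the lithium alkoxide F5 (not isolated), to the spirocycle (R)-3'-(benzyloxy)-2-{2-[(tert-butyldimethylsilyl)oxy]ethyl}-7-methoxy-7'-methylspiro[isoindoline-1,2'-naphtho[1,8-bc]furan]-3-one F6. TBAF in THF at 0 °C removes the silyl group while the naphthol is still masked, giving the alcohol (R)-3'-(benzyloxy)-2-(2-hydroxyethyl)-7-methoxy-7'-methylspiro[isoindoline-1,2'-naphtho[1,8-bc]furan]-3-one F7. A short hydrogenolysis (H2, Pd/C, EtOAc, rt) then has to cleave only the fast aryl benzyl ether and gives 14.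

3. Step 3. Iodination at C1, which is crowded by the peri bromine at C8, may stall, revert by protodeiodination, or drift to C3. The fallback changes the halogen pattern and the basis of site selection, sets out from 5 and returns at 11 (and so at 13). Naphthol 5 is brominated with NBS (MeCN, 0 °C) to 1,8-dibromo-6-methylnaphthalen-2-ol F8, which carries the smaller halogen at C1, and benzylated (BnBr, K2CO3, DMF) to 2-(benzyloxy)-1,8-dibromo-6-methylnaphthalene F9. In step 6, t-BuLi (2.0 equiv, −78 °C) should exchange the C1 bromine selectively, because it is flanked by the benzyloxy group, which accelerates the exchange and stabilises the aryllithium. This gives the same aryllithium 11, and the step continues unchanged.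

Further compounds
F1 | step 6 | racemic 2-[2-(benzyloxy)ethyl]-3-[2-(benzyloxy)-8-bromo-6-methylnaphthalen-1-yl]-3-hydroxy-4-methoxyisoindolin-1-one | COc1cccc2c1C(O)(c1c(OCc3ccccc3)ccc3cc(C)cc(Br)c13)N(CCOCc1ccccc1)C2=O
F2 | step 6 | racemic 3'-(benzyloxy)-2-[2-(benzyloxy)ethyl]-7-methoxy-7'-methylspiro[isoindoline-1,2'-naphtho[1,8-bc]furan]-3-one | COc1cccc2c1C1(Oc3cc(C)cc4ccc(OCc5ccccc5)c1c34)N(CCOCc1ccccc1)C2=O
F3 | step 6 | (S)-3'-(benzyloxy)-2-[2-(benzyloxy)ethyl]-7-methoxy-7'-methylspiro[isoindoline-1,2'-naphtho[1,8-bc]furan]-3-one | COc1cccc2c1[C@]1(Oc3cc(C)cc4ccc(OCc5ccccc5)c1c34)N(CCOCc1ccccc1)C2=O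
F4 | step 7 | 2-{2-[(tert-butyldimethylsilyl)oxy]ethyl}-4-methoxyisoindoline-1,3-dione | COc1cccc2c1C(=O)N(CCO[Si](C)(C)C(C)(C)C)C2=O
F5 | step 7 | lithium 1-[2-(benzyloxy)-8-bromo-6-methylnaphthalen-1-yl]-2-{2-[(tert-butyldimethylsilyl)oxy]ethyl}-7-methoxy-3-oxoisoindolin-1-olate | COc1cccc2c1C(O[Li])(c1c(OCc3ccccc3)ccc3cc(C)cc(Br)c13)N(CCO[Si](C)(C)C(C)(C)C)C2=O
F6 | step 7 | (R)-3'-(benzyloxy)-2-{2-[(tert-butyldimethylsilyl)oxy]ethyl}-7-methoxy-7'-methylspiro[isoindoline-1,2'-naphtho[1,8-bc]furan]-3-one | COc1cccc2c1[C@@]1(Oc3cc(C)cc4ccc(OCc5ccccc5)c1c34)N(CCO[Si](C)(C)C(C)(C)C)C2=O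
F7 | step 7 | (R)-3'-(benzyloxy)-2-(2-hydroxyethyl)-7-methoxy-7'-methylspiro[isoindoline-1,2'-naphtho[1,8-bc]furan]-3-one | COc1cccc2c1[C@@]1(Oc3cc(C)cc4ccc(OCc5ccccc5)c1c34)N(CCO)C2=O
F8 | step 3 | 1,8-dibromo-6-methylnaphthalen-2-ol | Cc1cc(Br)c2c(Br)c(O)ccc2c1
F9 | step 3 | 2-(benzyloxy)-1,8-dibromo-6-methylnaphthalene | Cc1cc(Br)c2c(Br)c(OCc3ccccc3)ccc2c1
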